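**Retrosynthetic overview**
1. Target ⇒ side-chain oxirane by Shi epoxidation, ring oxirane by hydroxyl-directed epoxidation, ring carbinol by Luche reduction of a cis-6-acyloxy-2-methylcyclohex-2-enone.
2. cis ring ester ⇐ Mitsunobu inversion of a trans α'-ketol with (R)-2-methylbutanoic acid; ketol ⇐ enolate hydroxylation; angelate ⇐ esterification of the side-chain carbinol.
3. Six-membered ring, ring-to-side-chain C–C bond and its stereocentre ⇐ one step: enantioselective ring-expanding alkenylation of a bicyclo[3.1.0]hexenol with a 2-bromoallylic alcohol.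
4. Cyclopropanol ⇐ 2-methylcyclopent-2-enone (silyl dienol ether, Simmons–Smith); bromide ⇐ 2-bromoacrolein + allylmagnesium bromide (Brown allylation) + 2-methylbut-2-ene (cross-metathesis).
5. Ring order: cyclopentenone (bought) → fused cyclopropane → cyclohexenone by one-carbon ring expansion → ring oxirane → side-chain oxirane.

Assumption: 2-bromoacrolein, angelic acid and (R)-2-methylbutanoic acid are bought as such; racemic compounds are written as one enantiomer in SMILES.

**Step 1**
Reactants: 1 2-bromoprop-2-enal (2-bromoacrolein); 2 allylmagnesium bromide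
Product: 5 (3S)-2-bromohexa-1,5-dien-3-ol, via (−)-B-allyldiisopinocampheylborane 3 (not isolated), via diisopinocampheylborinate of the carbinol 4 (not isolated)
Conditions: (−)-Ipc2BOMe [from (+)-α-pinene], 2, Et2O, 0 °C → rt; then 1, −78 °C; then NaOH, H2O2, 0 °C → rt
Reagents that add atoms: none
Why: Brown asymmetric allylboration through a closed chair transition state, the (+)-α-pinene-derived borane delivering allyl to the Si face of the aldehyde, which gives the (S)-carbinol here because C(Br)=CH2 outranks allyl (the same facial sense that gives (S)-1-phenylbut-3-en-1-ol from benzaldehyde).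

**Step 2**
Reactants: 5 (3S)-2-bromohexa-1,5-dien-3-ol; 6 2-methylbut-2-ene
Product: 7 (3S)-2-bromo-6-methylhepta-1,5-dien-3-ol
Conditions: second-generation Grubbs catalyst RuCl2(=CHPh)(H2IMes)(PCy3) (3 mol %), 6 (excess, co-solvent), CH2Cl2, 40 °C, sealed tube
Reagents that add atoms: none
Why: Olefin cross-metathesis in which only the monosubstituted alkene reacts (the 2-bromo-1,1-disubstituted alkene is inert), converting allyl into prenyl without touching the carbinol stereocentre.

**Step 3**
Reactants: 8 2-methylcyclopent-2-en-1-one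
Product: 10 trimethyl[(5-methylcyclopenta-1,4-dien-1-yl)oxy]silane, via lithium dienolate 9 (not isolated)
Conditions: LiN(iPr)2, THF, −78 °C; Me3SiCl; pentane, filtration, kept cold and used at once
Reagents that add atoms: chlorotrimethylsilane, C[Si](C)(C)Cl
Why: Kinetic α'-deprotonation of the enone and O-silylation (cross-conjugated silyl dienol ether formation), no stereocentre being formed.

**Step 4**
Reactants: 10 trimethyl[(5-methylcyclopenta-1,4-dien-1-yl)oxy]silane
Product: 12 2-methylbicyclo[3.1.0]hex-2-en-1-ol (racemic), via its trimethylsilyl ether 11 (not isolated)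
Conditions: Et2Zn, CH2I2, CH2Cl2, −20 → 0 °C; then K2CO3 (cat.), MeOH, 0 °C
Reagents that add atoms: diiodomethane, C(I)I
Why: Furukawa–Simmons–Smith cyclopropanation, which takes the more electron-rich silyl enol ether double bond of the 2-siloxydiene; the ring fusion is necessarily cis and the racemate suffices because both stereocentres are erased in step 5.

**Step 5**
Reactants: 12 2-methylbicyclo[3.1.0]hex-2-en-1-ol (racemic, 1.5 equiv); 7 (3S)-2-bromo-6-methylhepta-1,5-dien-3-ol
Product: 13 (5R)-5-[(3S)-3-hydroxy-6-methylhepta-1,5-dien-2-yl]-2-methylcyclohex-2-en-1-one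
Conditions: NiBr2(dme) (10 mol %), chiral indanyl-substituted bis(oxazoline) ligand (12 mol %, enantiomer giving 5R), 4CzIPN (2 mol %), K2HPO4, DMA, blue LEDs (450 nm), 10 °C
Reagents that add atoms: none
Why: Proposed new method: photoinduced proton-coupled oxidation of the cyclopropanol O–H by excited 4CzIPN/phosphate gives an alkoxy radical whose strain-driven β-scission cleaves the internal ring-fusion bond, so the five-membered ring expands to the secondary β-keto radical of 2-methylcyclohex-2-enone (both stereocentres of racemic 12 are erased, so the process is stereoconvergent); the radical is captured by the bis(oxazoline)Ni(alkenyl)Br complex formed by oxidative addition of 7 to zerovalent nickel, and carbonyl-chelated reductive elimination from trivalent nickel forms the ring–C(sp2) bond and sets (5R) under ligand control, the 4CzIPN radical anion returning monovalent nickel to the zerovalent state; the closest known reactions are the Saegusa–Ito FeCl3 ring expansion of 1-siloxybicyclo[n.1.0]alkanes, photoredox/nickel ring-opening cross-coupling of monocyclic cyclopropanols and nickel-catalysed enantioconvergent alkenylation of secondary alkyl radicals.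

**Step 6**
Reactants: 13 (5R)-5-[(3S)-3-hydroxy-6-methylhepta-1,5-dien-2-yl]-2-methylcyclohex-2-en-1-one; 14 angelic acid [(2Z)-2-methylbut-2-enoic acid]
Product: 16 (3S)-6-methyl-2-[(1R)-4-methyl-5-oxocyclohex-3-en-1-yl]hepta-1,5-dien-3-yl (2Z)-2-methylbut-2-enoate, via angelic 2,4,6-trichlorobenzoic anhydride 15 (not isolated)
Conditions: 14, 2,4,6-Cl3C6H2COCl, Et3N, toluene, rt; then 13, toluene, 80 °C (no DMAP)
Reagents that add atoms: none
Why: Yamaguchi-type mixed-anhydride esterification run without a nucleophilic catalyst so that the (Z)-enoate does not isomerise to the tiglate, the carbinol configuration being retained because only the O–H bond reacts.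

**Step 7**
Reactants: 16 (3S)-6-methyl-2-[(1R)-4-methyl-5-oxocyclohex-3-en-1-yl]hepta-1,5-dien-3-yl (2Z)-2-methylbut-2-enoate
Product: 18 (3S)-2-[(1S,2S)-2-hydroxy-4-methyl-3-oxocyclohex-4-en-1-yl]-6-methylhepta-1,5-dien-3-yl (2Z)-2-methylbut-2-enoate (hydroxyl trans to the side chain), via potassium dienolate 17 (not isolated)
Conditions: KN(SiMe3)2, THF, −78 °C; then (±)-trans-2-(phenylsulfonyl)-3-phenyloxaziridine, −78 °C; NH4Cl (aq)
Reagents that add atoms: 2-(phenylsulfonyl)-3-phenyloxaziridine (Davis reagent), O=S(=O)(c1ccccc1)N1OC1c1ccccc1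
Why: Davis hydroxylation of the kinetic α'-enolate (the ketone α'-H is far more acidic than any ester position), the oxidant approaching anti to the adjacent ring substituent so that the trans ketol is expected as the major isomer.

**Step 8**
Reactants: 18 the trans ketol; 19 (2R)-2-methylbutanoic acid
Product: 20 (1R,6S)-3-methyl-6-[(3S)-6-methyl-3-{[(2Z)-2-methylbut-2-enoyl]oxy}hepta-1,5-dien-2-yl]-2-oxocyclohex-3-en-1-yl (2R)-2-methylbutanoate (ester cis to the side chain)
Conditions: PPh3, DIAD, toluene, 0 °C → rt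
Reagents that add atoms: none
Why: Mitsunobu esterification, in which SN2 displacement of the oxyphosphonium group at the α-keto carbon inverts that centre and so places the ester cis to the side chain, the stereocentre of the acid not being involved.

**Step 9**
Reactants: 20 the cis α'-acyloxy enone
Product: 21 (1R,2S,6S)-2-hydroxy-3-methyl-6-[(3S)-6-methyl-3-{[(2Z)-2-methylbut-2-enoyl]oxy}hepta-1,5-dien-2-yl]cyclohex-3-en-1-yl (2R)-2-methylbutanoate (all-cis)
Conditions: NaBH4, CeCl3·7H2O, MeOH, −78 °C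
Reagents that add atoms: none
Why: Luche 1,2-reduction, hydride adding anti to the axial α-acyloxy group (the same facial sense as carvone → cis-carveol), so the new hydroxyl is cis to both the ester and the side chain.

**Step 10**
Reactants: 21 the all-cis allylic alcohol
Product: 22 (1R,2R,3R,4S,6S)-2-hydroxy-1-methyl-4-[(3S)-6-methyl-3-{[(2Z)-2-methylbut-2-enoyl]oxy}hepta-1,5-dien-2-yl]-7-oxabicyclo[4.1.0]heptan-3-yl (2R)-2-methylbutanoate
Conditions: VO(acac)2 (5 mol %), tBuOOH, CH2Cl2, 0 °C → rt
Reagents that add atoms: tert-butyl hydroperoxide, CC(C)(C)OO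
Why: Hydroxyl-directed vanadium-catalysed epoxidation, oxygen being delivered to the ring alkene syn to the allylic hydroxyl while the other alkenes, which lack a free allylic hydroxyl, are left alone.

**Step 11**
Reactants: 22 the ring epoxy alcohol
Product: 23 (1R,2R,3R,4S,6S)-4-{(3S)-4-[(2R)-3,3-dimethyloxiran-2-yl]-3-{[(2Z)-2-methylbut-2-enoyl]oxy}but-1-en-2-yl}-2-hydroxy-1-methyl-7-oxabicyclo[4.1.0]heptan-3-yl (2R)-2-methylbutanoate (CNP0181486.1)
Conditions: D-fructose-derived Shi ketone (30 mol %), KHSO5 (as 2KHSO5·KHSO4·K2SO4), K2CO3, Bu4NHSO4, MeCN/DMM/aqueous Na2B4O7 buffer, −10 → 0 °C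
Reagents that add atoms: potassium peroxymonosulfate, [K+].[O-]S(=O)(=O)OO
Why: Shi asymmetric epoxidation through the spiro transition state, chemoselective for the electron-rich trisubstituted prenyl alkene over the 1,1-disubstituted alkene and the enoate, the D-fructose-derived ketone giving the (R)-oxirane.

**Compound list**
1 | 2-bromoprop-2-enal (2-bromoacrolein) | C=C(Br)C=O | starting material
2 | allylmagnesium bromide | C=CC[Mg]Br | starting material
3 | (−)-B-allyldiisopinocampheylborane | C=CCB([C@@H]1C[C@@H]2C[C@H]([C@H]1C)C2(C)C)[C@@H]1C[C@@H]2C[C@H]([C@H]1C)C2(C)C | intermediate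
4 | (3S)-2-bromohexa-1,5-dien-3-yl diisopinocampheylborinate | C=CC[C@H](OB([C@@H]1C[C@@H]2C[C@H]([C@H]1C)C2(C)C)[C@@H]1C[C@@H]2C[C@H]([C@H]1C)C2(C)C)C(Br)=C | intermediate
5 | (3S)-2-bromohexa-1,5-dien-3-ol | C=CC[C@H](O)C(Br)=C | intermediate
6 | 2-methylbut-2-ene | CC=C(C)C | starting material
7 | (3S)-2-bromo-6-methylhepta-1,5-dien-3-ol | CC(C)=CC[C@H](O)C(Br)=C | intermediate
8 | 2-methylcyclopent-2-en-1-one | CC1=CCCC1=O | starting material
9 | lithium 5-methylcyclopenta-1,4-dien-1-olate | CC1=CCC=C1[O-].[Li+] | intermediate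
10 | trimethyl[(5-methylcyclopenta-1,4-dien-1-yl)oxy]silane | CC1=CCC=C1O[Si](C)(C)C | intermediate
11 | trimethyl[(2-methylbicyclo[3.1.0]hex-2-en-1-yl)oxy]silane (racemic, cis-fused) | CC1=CC[C@H]2C[C@@]12O[Si](C)(C)C | intermediate
12 | 2-methylbicyclo[3.1.0]hex-2-en-1-ol (racemic, cis-fused) | CC1=CC[C@H]2C[C@@]12O | intermediate
13 | (5R)-5-[(3S)-3-hydroxy-6-methylhepta-1,5-dien-2-yl]-2-methylcyclohex-2-en-1-one | C=C([C@H](CC=C(C)C)O)[C@@H]1CC=C(C)C(=O)C1 | intermediate
14 | angelic acid, (2Z)-2-methylbut-2-enoic acid | C/C=C(/C)C(=O)O | starting material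
15 | (2Z)-2-methylbut-2-enoic 2,4,6-trichlorobenzoic anhydride | C/C=C(/C)C(=O)OC(=O)c1c(Cl)cc(Cl)cc1Cl | intermediate
16 | (3S)-6-methyl-2-[(1R)-4-methyl-5-oxocyclohex-3-en-1-yl]hepta-1,5-dien-3-yl (2Z)-2-methylbut-2-enoate | C=C([C@H](CC=C(C)C)OC(=O)/C(C)=C\C)[C@@H]1CC=C(C)C(=O)C1 | intermediate
17 | potassium cross-conjugated dienolate of 16 | C=C([C@H](CC=C(C)C)OC(=O)/C(C)=C\C)[C@@H]1CC=C(C)C([O-])=C1.[K+] | intermediate
18 | (3S)-2-[(1S,2S)-2-hydroxy-4-methyl-3-oxocyclohex-4-en-1-yl]-6-methylhepta-1,5-dien-3-yl (2Z)-2-methylbut-2-enoate | C=C([C@H](CC=C(C)C)OC(=O)/C(C)=C\C)[C@@H]1CC=C(C)C(=O)[C@H]1O | intermediate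
19 | (2R)-2-methylbutanoic acid | CC[C@@H](C)C(=O)O | starting material
20 | (1R,6S)-3-methyl-6-[(3S)-6-methyl-3-{[(2Z)-2-methylbut-2-enoyl]oxy}hepta-1,5-dien-2-yl]-2-oxocyclohex-3-en-1-yl (2R)-2-methylbutanoate | C=C([C@H](CC=C(C)C)OC(=O)/C(C)=C\C)[C@@H]1CC=C(C)C(=O)[C@@H]1OC(=O)[C@H](C)CC | intermediate
21 | (1R,2S,6S)-2-hydroxy-3-methyl-6-[(3S)-6-methyl-3-{[(2Z)-2-methylbut-2-enoyl]oxy}hepta-1,5-dien-2-yl]cyclohex-3-en-1-yl (2R)-2-methylbutanoate | C=C([C@H](CC=C(C)C)OC(=O)/C(C)=C\C)[C@@H]1CC=C(C)[C@H](O)[C@@H]1OC(=O)[C@H](C)CC | intermediate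
22 | (1R,2R,3R,4S,6S)-2-hydroxy-1-methyl-4-[(3S)-6-methyl-3-{[(2Z)-2-methylbut-2-enoyl]oxy}hepta-1,5-dien-2-yl]-7-oxabicyclo[4.1.0]heptan-3-yl (2R)-2-methylbutanoate | C=C([C@H](CC=C(C)C)OC(=O)/C(C)=C\C)[C@@H]1C[C@@H]2O[C@]2(C)[C@H](O)[C@@H]1OC(=O)[C@H](C)CC | intermediate
23 | (1R,2R,3R,4S,6S)-4-{(3S)-4-[(2R)-3,3-dimethyloxiran-2-yl]-3-{[(2Z)-2-methylbut-2-enoyl]oxy}but-1-en-2-yl}-2-hydroxy-1-methyl-7-oxabicyclo[4.1.0]heptan-3-yl (2R)-2-methylbutanoate | C=C([C@H](C[C@H]1OC1(C)C)OC(=O)/C(C)=C\C)[C@@H]1C[C@@H]2O[C@]2(C)[C@H](O)[C@@H]1OC(=O)[C@H](C)CC | target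

**Totals**
Total step count: 11. Longest linear sequence: 9 steps (steps 1, 2, 5–11; the ring branch, steps 3, 4, 5–11, is equally long).

**Three steps most likely to fail**

Step 4, the cyclopropanation. Diene 10 is a 2-siloxycyclopentadiene and may undergo 1,5-hydrogen shift, Diels–Alder dimerisation or double cyclopropanation before the mono-adduct forms. The fallback avoids the diene; it sets out from 8 and comes back at 12. The kinetic lithium enolate of 8 is alkylated with (iodomethyl)tributylstannane, ICH2SnBu3, to give 2-methyl-5-[(tributylstannyl)methyl]cyclopent-2-en-1-one F1. TiCl4 (CH2Cl2, −78 °C) then closes this β-stannyl ketone to 12 by destannylative 1,3-cyclisation onto the activated carbonyl.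

Step 5, the proposed ring-expanding alkenylation. Risks are external instead of internal β-scission, β-hydride loss at nickel leading to o-cresol, and insufficient enantiocontrol at a centre with no adjacent directing group. The fallback uses known reactions only; it sets out from 7 and comes back at 13.
- Miyaura borylation of 7 (B2pin2, PdCl2(PPh3)2, KOPh, toluene, 50 °C) gives (3S)-6-methyl-2-(4,4,5,5-tetramethyl-1,3,2-dioxaborolan-2-yl)hepta-1,5-dien-3-ol F2.
- Commercial 2-methylcyclohexanone is converted (LiN(iPr)2, Me3SiCl) into its kinetic silyl enol ether trimethyl[(6-methylcyclohex-1-en-1-yl)oxy]silane F3, and Saegusa–Ito oxidation (Pd(OAc)2, MeCN) gives 6-methylcyclohex-2-en-1-one F4.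
- Hayashi–Miyaura conjugate addition of F2 to F4 (Rh(acac)(C2H4)2, (R)-BINAP, dioxane/H2O, 100 °C) sets the ring stereocentre under catalyst control. It gives (5R)-5-[(3S)-3-hydroxy-6-methylhepta-1,5-dien-2-yl]-2-methylcyclohexan-1-one F5 as a mixture of epimers at the methyl-bearing carbon.
- Thermodynamic silylation (Me3SiOTf, Et3N) gives the bis-silyl compound trimethylsilyl enol ether/trimethylsilyl ether F6. A second Saegusa–Ito oxidation with acidic work-up removes the epimeric centre and gives 13.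

Step 8, the Mitsunobu inversion. The ketol is hindered, and elimination towards a phenol or epimerisation of the α-acyloxy ketone can compete. The fallback replaces the redox condensation by an isolated sulfonate and a preformed carboxylate; it sets out from 18 and comes back at 20. Triflation of 18 (Tf2O, 2,6-lutidine, CH2Cl2, −78 °C) gives the α-keto triflate (3S)-6-methyl-2-[(1S,2S)-4-methyl-3-oxo-2-{[(trifluoromethyl)sulfonyl]oxy}cyclohex-4-en-1-yl]hepta-1,5-dien-3-yl (2Z)-2-methylbut-2-enoate F7. SN2 displacement with cesium (2R)-2-methylbutanoate F8 (from 19 and Cs2CO3; 18-crown-6, toluene, 0 °C) then gives 20 with inversion.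

**Further compounds**
F1 | step 4 | 2-methyl-5-[(tributylstannyl)methyl]cyclopent-2-en-1-one (racemic) | CC1=CCC(C[Sn](CCCC)(CCCC)CCCC)C1=O
F2 | step 5 | (3S)-6-methyl-2-(4,4,5,5-tetramethyl-1,3,2-dioxaborolan-2-yl)hepta-1,5-dien-3-ol | CC(C)=CC[C@H](O)C(=C)B1OC(C)(C)C(C)(C)O1
F3 | step 5 | trimethyl[(6-methylcyclohex-1-en-1-yl)oxy]silane (racemic) | CC1CCCC=C1O[Si](C)(C)C
F4 | step 5 | 6-methylcyclohex-2-en-1-one (racemic) | CC1CCC=CC1=O
F5 | step 5 | (5R)-5-[(3S)-3-hydroxy-6-methylhepta-1,5-dien-2-yl]-2-methylcyclohexan-1-one (epimers at C2) | C=C([C@H](CC=C(C)C)O)[C@@H]1CCC(C)C(=O)C1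
F6 | step 5 | trimethyl({(5R)-2-methyl-5-[(3S)-6-methyl-3-(trimethylsilyloxy)hepta-1,5-dien-2-yl]cyclohex-1-en-1-yl}oxy)silane | C=C([C@H](CC=C(C)C)O[Si](C)(C)C)[C@@H]1CCC(C)=C(O[Si](C)(C)C)C1
F7 | step 8 | (3S)-6-methyl-2-[(1S,2S)-4-methyl-3-oxo-2-{[(trifluoromethyl)sulfonyl]oxy}cyclohex-4-en-1-yl]hepta-1,5-dien-3-yl (2Z)-2-methylbut-2-enoate | C=C([C@H](CC=C(C)C)OC(=O)/C(C)=C\C)[C@@H]1CC=C(C)C(=O)[C@H]1OS(=O)(=O)C(F)(F)F
F8 | step 8 | cesium (2R)-2-methylbutanoate | CC[C@@H](C)C(=O)[O-].[Cs+]
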